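The ten-membered ring is cut between C8 and C9 (germacrane numbering). The target's C8 carbinol is homoallylic to the E-configured C1=C10 alkene, so C8 is treated as a masked acyl anion (a nitronate) and C9–C10–C1 as a π-allyl cation. The key step, a palladium-catalysed intramolecular allylic alkylation, closes the carbocycle on a preformed trans-lactone (C6, C7, C11, C12, O) with both trisubstituted alkenes already in place; the nitro group is then turned into the C8 oxygen. Its precursor is an open-chain nitromethyl lactone bearing an allylic methyl carbonate, built from a syn-carbocupration-derived dienoate through an α-methylbutenolide.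

Key step: step 10

Remark: locants follow germacrane numbering (C1–C10 ring, C6/C7 lactone fusion, C11–C13 lactone α-carbon, carbonyl and methyl, C14 methyl on C10, C15 oxygenated carbon on C4); the C8 oxygen is α (8S), the ring-trans C4=C5 alkene is Z by CIP, and compounds 1, 3, 6, 14 and 20 are taken as purchasable.

Step 1
Reactants: 1 methyl 4-hydroxybut-2-ynoate
Product: 2 methyl 4-{[tert-butyl(dimethyl)silyl]oxy}but-2-ynoate
Conditions: TBSCl, imidazole, CH2Cl2, 0 °C to rt
Reagents that add atoms: tert-butyldimethylsilyl chloride, CC(C)(C)[Si](C)(C)Cl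
Why: Standard silyl ether formation on the primary alcohol; the TBS group carries the C15 oxygen through the route and is the only protecting group needed.

Step 2
Reactants: 3 5-bromo-2-methylpent-2-ene; 2 methyl 4-{[tert-butyl(dimethyl)silyl]oxy}but-2-ynoate
Product: 5 methyl (2Z)-3-({[tert-butyl(dimethyl)silyl]oxy}methyl)-7-methylocta-2,6-dienoate, via (4-methylpent-3-en-1-yl)magnesium bromide 4 (not isolated)
Conditions: Mg, THF, rt; CuBr·SMe2, THF/Me2S, −45 °C; then 2, −78 °C; MeOH then aq. NH4Cl at −78 °C
Reagents that add atoms: none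
Why: Organocopper conjugate addition (syn-carbocupration) to the ynoate adds the homoprenyl group and copper cis, and protonation of the alkenylcopper at −78 °C with retention should give the (2Z)-enoate with CH2OTBS cis to the ester, which is the ring-trans C4=C5 geometry of the target.

Step 3
Reactants: 5 methyl (2Z)-3-({[tert-butyl(dimethyl)silyl]oxy}methyl)-7-methylocta-2,6-dienoate; 6 1-propynyllithium
Product: 7 (5Z)-6-({[tert-butyl(dimethyl)silyl]oxy}methyl)-10-methylundeca-5,9-dien-2-yn-4-one
Conditions: 6, BF3·OEt2, THF, −78 °C; then 5, −78 °C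
Reagents that add atoms: none
Why: BF3-mediated acylation of the lithium acetylide by the ester should stop at the ynone, because the borate-stabilised tetrahedral adduct collapses only on work-up and conjugate addition is blocked by the fully substituted β-carbon.

Step 4
Reactants: 7 (5Z)-6-({[tert-butyl(dimethyl)silyl]oxy}methyl)-10-methylundeca-5,9-dien-2-yn-4-one
Product: 8 (4R,5Z)-6-({[tert-butyl(dimethyl)silyl]oxy}methyl)-10-methylundeca-5,9-dien-2-yn-4-ol
Conditions: (R)-2-methyl-CBS-oxazaborolidine (0.3 equiv), catecholborane, toluene, −78 °C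
Reagents that add atoms: none
Why: Corey–Bakshi–Shibata reduction, in which the slim propynyl group is the small and the β,β-disubstituted alkenyl group the large substituent, so the (R)-oxazaborolidine should direct hydride to the face that gives the (4R)-alcohol (C6 of the target) while catecholborane at −78 °C leaves the alkenes and alkyne untouched.

Step 5
Reactants: 8 (4R,5Z)-6-({[tert-butyl(dimethyl)silyl]oxy}methyl)-10-methylundeca-5,9-dien-2-yn-4-ol
Product: 10 (2Z,4R,5Z)-6-({[tert-butyl(dimethyl)silyl]oxy}methyl)-2-iodo-10-methylundeca-2,5,9-trien-4-ol, via cyclic sodium vinylalanate 9 (not isolated)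
Conditions: NaAlH2(OCH2CH2OMe)2, THF, 0 °C to rt; EtOAc; then I2, THF, −78 °C
Reagents that add atoms: iodine, II
Why: Hydroxyl-directed trans-hydroalumination of the propargylic alcohol places aluminium on the distal alkyne carbon cis to the carbinol, and iodinolysis with retention should give the (2Z)-iodoalkene with iodine and the carbinol cis, as lactone closure requires.

Step 6
Reactants: 10 (2Z,4R,5Z)-6-({[tert-butyl(dimethyl)silyl]oxy}methyl)-2-iodo-10-methylundeca-2,5,9-trien-4-ol
Product: 11 (5R)-5-[(1Z)-2-({[tert-butyl(dimethyl)silyl]oxy}methyl)-6-methylhepta-1,5-dien-1-yl]-3-methylfuran-2(5H)-one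
Conditions: Pd(PPh3)4 (5 mol %), CO (1 atm), K2CO3, THF, 40 °C
Reagents that add atoms: carbon monoxide, [C-]#[O+]
Why: Palladium-catalysed carbonylative lactonisation (oxidative addition to the C–I bond, CO insertion, capture of the acylpalladium by the cis hydroxyl) should give the α-methylbutenolide with retention of alkene geometry and of the C6 centre under a mild heterogeneous base.

Step 7
Reactants: 11 (5R)-5-[(1Z)-2-({[tert-butyl(dimethyl)silyl]oxy}methyl)-6-methylhepta-1,5-dien-1-yl]-3-methylfuran-2(5H)-one
Product: 12 (5R)-5-[(1Z,5E)-2-({[tert-butyl(dimethyl)silyl]oxy}methyl)-7-hydroxy-6-methylhepta-1,5-dien-1-yl]-3-methylfuran-2(5H)-one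
Conditions: SeO2 (0.3 equiv), t-BuOOH, salicylic acid (cat.), CH2Cl2, 0 °C to rt
Reagents that add atoms: tert-butyl hydroperoxide, CC(C)(C)OO (its oxygen is relayed by catalytic SeO2)
Why: Riley allylic oxidation (ene reaction, then [2,3]-sigmatropic shift) should hydroxylate only the (E)-methyl of the electron-rich terminal alkene, since the butenolide alkene is conjugated and the C4=C5 alkene is deactivated by two allylic C–O bonds; this fixes the E geometry of the future C1=C10 alkene.

Step 8
Reactants: 12 (5R)-5-[(1Z,5E)-2-({[tert-butyl(dimethyl)silyl]oxy}methyl)-7-hydroxy-6-methylhepta-1,5-dien-1-yl]-3-methylfuran-2(5H)-one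
Product: 13 (2E,6Z)-6-({[tert-butyl(dimethyl)silyl]oxy}methyl)-2-methyl-7-[(2R)-4-methyl-5-oxo-2,5-dihydrofuran-2-yl]hepta-2,6-dien-1-yl methyl carbonate
Conditions: ClCO2Me, pyridine, CH2Cl2, 0 °C
Reagents that add atoms: methyl chloroformate, COC(=O)Cl
Why: Chloroformate acylation of the primary allylic alcohol gives the methyl carbonate, a leaving group that zerovalent palladium ionises without added base.

Step 9
Reactants: 13 (2E,6Z)-6-({[tert-butyl(dimethyl)silyl]oxy}methyl)-2-methyl-7-[(2R)-4-methyl-5-oxo-2,5-dihydrofuran-2-yl]hepta-2,6-dien-1-yl methyl carbonate; 14 nitromethane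
Product: 15 (2E,6Z)-6-({[tert-butyl(dimethyl)silyl]oxy}methyl)-2-methyl-7-[(2R,3R,4S)-4-methyl-3-(nitromethyl)-5-oxooxolan-2-yl]hepta-2,6-dien-1-yl methyl carbonate
Conditions: MeNO2 (solvent), DBU (0.2 equiv), 0 °C to rt
Reagents that add atoms: none
Why: Michael addition in which the nitronate adds to C7 anti to the C6 alkenyl group and the lactone enolate is protonated under equilibrating conditions to place the C11 methyl trans to the nitromethyl group (all-trans lactone); catalytic base at low temperature and the A(1,3)-twisted, poorly conjugating alkenyl group are expected to keep C6–H from being removed.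

Step 10
Reactants: 15 (2E,6Z)-6-({[tert-butyl(dimethyl)silyl]oxy}methyl)-2-methyl-7-[(2R,3R,4S)-4-methyl-3-(nitromethyl)-5-oxooxolan-2-yl]hepta-2,6-dien-1-yl methyl carbonate
Product: 16 (6R,7R,11S)-15-{[tert-butyl(dimethyl)silyl]oxy}-8-nitrogermacra-1(10)E,4Z-dien-6,12-olide (both C8 epimers)
Conditions: Pd2(dba)3·CHCl3 (5 mol %), dppe (12 mol %), THF, 50 °C, syringe-pump addition of 15 over 12 h (final about 1 mM)
Reagents that add atoms: none
Why: Zerovalent palladium ionises the primary allylic carbonate to a syn π-allylpalladium cation spanning C9–C10–C1, the expelled methyl carbonate loses CO2, and the methoxide so formed deprotonates only the nitromethyl group (far more acidic than the lactone α-CH), whose nitronate carbon C8 then attacks C9 on the face away from the metal. The closest known reaction type is the Tsuji–Trost allylation of nitroalkanes with allylic carbonates under neutral conditions, which is also established for medium-ring carbocycles with stabilised carbanions. The ten-membered carbocycle is closed in the endo mode with respect to the allyl unit (C9, C10 and C1 all end up in the ring), the trans-fused lactone being a spectator. The new stereocentre C8 forms as an inconsequential epimer mixture because it becomes sp2 in step 11, while C6, C7 and C11 are not touched. The step needs attack at C9 and not C1 (attack at C1 would give an eight-membered ring holding a trans alkene, and C9 is the unsubstituted terminus), retention of the E geometry at C1=C10 (the syn π-allyl complex should be trapped faster than it isomerises), C- over O-allylation (O-allyl nitronates re-ionise) and ring closure over oligomerisation (slow addition, high dilution). It also needs the carbonate to ionise in preference to the allylic lactone C6–O bond, which the far higher reactivity of carbonates without added base should secure.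

Step 11
Reactants: 16 (6R,7R,11S)-15-{[tert-butyl(dimethyl)silyl]oxy}-8-nitrogermacra-1(10)E,4Z-dien-6,12-olide
Product: 18 (6R,7S,11S)-15-{[tert-butyl(dimethyl)silyl]oxy}-8-oxogermacra-1(10)E,4Z-dien-6,12-olide (the C7 label changes by CIP priority only), via potassium nitronate 17 (not isolated)
Conditions: KOt-Bu (1.05 equiv), THF, −78 to 0 °C; then TiCl3, NH4OAc, H2O/THF (pH 5–6), 0 °C to rt
Reagents that add atoms: water, O
Why: Reductive Nef reaction in which trivalent titanium reduces the preformed nitronate through the oxime to the imine, which hydrolyses to the C8 ketone at pH 5–6, conditions chosen to avoid both base-induced β-elimination of the lactone oxygen and acid-triggered transannular cyclisation.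

Step 12
Reactants: 18 (6R,7S,11S)-15-{[tert-butyl(dimethyl)silyl]oxy}-8-oxogermacra-1(10)E,4Z-dien-6,12-olide
Product: 19 (6R,7R,8R,11S)-15-{[tert-butyl(dimethyl)silyl]oxy}-8-hydroxygermacra-1(10)E,4Z-dien-6,12-olide (8β-alcohol)
Conditions: LiBH(s-Bu)3 (1.1 equiv), THF, −78 °C; AcOH/THF quench at −78 °C
Reagents that add atoms: none
Why: Substrate-controlled reduction with a bulky trialkylborohydride, in which hydride should attack C8 from the open α (peripheral) face because the β face is screened by the C14 methyl group lying over C8 in the crown conformer and by the β-oriented C7–C11 bond, giving the axial 8β (8R) alcohol; the cold acidic quench prevents migration of the lactone to O8.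

Step 13
Reactants: 20 2-(hydroxymethyl)prop-2-enoic acid
Product: 21 2-(acetoxymethyl)prop-2-enoic acid
Conditions: Ac2O (1.2 equiv), H2SO4 (cat.), 0 °C to rt; then H2O
Reagents that add atoms: acetic anhydride, CC(=O)OC(C)=O
Why: Acid-catalysed O-acetylation of the primary allylic alcohol, any mixed anhydride at the carboxyl group being hydrolysed during aqueous work-up.

Step 14
Reactants: 19 (6R,7R,8R,11S)-15-{[tert-butyl(dimethyl)silyl]oxy}-8-hydroxygermacra-1(10)E,4Z-dien-6,12-olide; 21 2-(acetoxymethyl)prop-2-enoic acid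
Product: 22 (6R,7R,8S,11S)-8-{[2-(acetoxymethyl)prop-2-enoyl]oxy}-15-{[tert-butyl(dimethyl)silyl]oxy}germacra-1(10)E,4Z-dien-6,12-olide
Conditions: PPh3, DIAD (betaine preformed, slight excess of DIAD), THF, 0 °C; then 19 and 21, 0 °C to rt
Reagents that add atoms: none
Why: Mitsunobu esterification in which the alkoxyphosphonium ion of the axial 8β-alcohol is displaced by the carboxylate of 21 from the unhindered α (equatorial) side with inversion, setting the 8α (8S) ester; the PPh3–DIAD betaine is preformed so that no free phosphine meets the acrylate.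

Step 15
Reactants: 22 (6R,7R,8S,11S)-8-{[2-(acetoxymethyl)prop-2-enoyl]oxy}-15-{[tert-butyl(dimethyl)silyl]oxy}germacra-1(10)E,4Z-dien-6,12-olide
Product: 23 (6R,7R,8S,11S)-8-{[2-(acetoxymethyl)prop-2-enoyl]oxy}-15-hydroxygermacra-1(10)E,4Z-dien-6,12-olide (CNP0291063.1)
Conditions: HF·pyridine, pyridine, THF, 0 °C
Reagents that add atoms: none
Why: Buffered fluoride-mediated desilylation (Si–F bond formation) should free the primary allylic alcohol without touching the acrylate, the allylic acetate, the lactone or the acid-sensitive 1(10),4-diene.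

Compound list
1 | methyl 4-hydroxybut-2-ynoate | COC(=O)C#CCO | starting material
2 | methyl 4-{[tert-butyl(dimethyl)silyl]oxy}but-2-ynoate | COC(=O)C#CCO[Si](C)(C)C(C)(C)C | intermediate
3 | 5-bromo-2-methylpent-2-ene | CC(C)=CCCBr | starting material
4 | (4-methylpent-3-en-1-yl)magnesium bromide | CC(C)=CCC[Mg]Br | intermediate
5 | methyl (2Z)-3-({[tert-butyl(dimethyl)silyl]oxy}methyl)-7-methylocta-2,6-dienoate | COC(=O)/C=C(CO[Si](C)(C)C(C)(C)C)/CCC=C(C)C | intermediate
6 | 1-propynyllithium | [Li]C#CC | starting material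
7 | (5Z)-6-({[tert-butyl(dimethyl)silyl]oxy}methyl)-10-methylundeca-5,9-dien-2-yn-4-one | CC#CC(=O)/C=C(CO[Si](C)(C)C(C)(C)C)/CCC=C(C)C | intermediate
8 | (4R,5Z)-6-({[tert-butyl(dimethyl)silyl]oxy}methyl)-10-methylundeca-5,9-dien-2-yn-4-ol | CC#C[C@H](O)/C=C(CO[Si](C)(C)C(C)(C)C)/CCC=C(C)C | intermediate
9 | cyclic sodium vinylalanate of 8 (five-membered O–Al–C(CH3)=CH–CH ring, aluminium carrying two 2-methoxyethoxy groups) | CC1=C[C@@H](/C=C(CO[Si](C)(C)C(C)(C)C)/CCC=C(C)C)O[Al-]1(OCCOC)OCCOC.[Na+] | intermediate
10 | (2Z,4R,5Z)-6-({[tert-butyl(dimethyl)silyl]oxy}methyl)-2-iodo-10-methylundeca-2,5,9-trien-4-ol | C/C(I)=C/[C@H](O)/C=C(CO[Si](C)(C)C(C)(C)C)/CCC=C(C)C | intermediate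
11 | (5R)-5-[(1Z)-2-({[tert-butyl(dimethyl)silyl]oxy}methyl)-6-methylhepta-1,5-dien-1-yl]-3-methylfuran-2(5H)-one | CC1=C[C@@H](/C=C(CO[Si](C)(C)C(C)(C)C)/CCC=C(C)C)OC1=O | intermediate
12 | (5R)-5-[(1Z,5E)-2-({[tert-butyl(dimethyl)silyl]oxy}methyl)-7-hydroxy-6-methylhepta-1,5-dien-1-yl]-3-methylfuran-2(5H)-one | CC1=C[C@@H](/C=C(CO[Si](C)(C)C(C)(C)C)/CC/C=C(\C)CO)OC1=O | intermediate
13 | (2E,6Z)-6-({[tert-butyl(dimethyl)silyl]oxy}methyl)-2-methyl-7-[(2R)-4-methyl-5-oxo-2,5-dihydrofuran-2-yl]hepta-2,6-dien-1-yl methyl carbonate | CC1=C[C@@H](/C=C(CO[Si](C)(C)C(C)(C)C)/CC/C=C(\C)COC(=O)OC)OC1=O | intermediate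
14 | nitromethane | C[N+](=O)[O-] | starting material
15 | (2E,6Z)-6-({[tert-butyl(dimethyl)silyl]oxy}methyl)-2-methyl-7-[(2R,3R,4S)-4-methyl-3-(nitromethyl)-5-oxooxolan-2-yl]hepta-2,6-dien-1-yl methyl carbonate | O=C1O[C@H](/C=C(CO[Si](C)(C)C(C)(C)C)/CC/C=C(\C)COC(=O)OC)[C@@H](C[N+](=O)[O-])[C@@H]1C | intermediate
16 | (6R,7R,11S)-15-{[tert-butyl(dimethyl)silyl]oxy}-8-nitrogermacra-1(10)E,4Z-dien-6,12-olide (both C8 epimers) | [O-][N+](=O)C1C/C(C)=C/CC/C(CO[Si](C)(C)C(C)(C)C)=C/[C@H]2OC(=O)[C@@H](C)[C@H]12 | intermediate
17 | potassium nitronate of 16 | [K+].[O-][N+]([O-])=C1C/C(C)=C/CC/C(CO[Si](C)(C)C(C)(C)C)=C/[C@H]2OC(=O)[C@@H](C)[C@H]12 | intermediate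
18 | (6R,7S,11S)-15-{[tert-butyl(dimethyl)silyl]oxy}-8-oxogermacra-1(10)E,4Z-dien-6,12-olide | O=C1C/C(C)=C/CC/C(CO[Si](C)(C)C(C)(C)C)=C/[C@H]2OC(=O)[C@@H](C)[C@H]12 | intermediate
19 | (6R,7R,8R,11S)-15-{[tert-butyl(dimethyl)silyl]oxy}-8-hydroxygermacra-1(10)E,4Z-dien-6,12-olide | O[C@@H]1C/C(C)=C/CC/C(CO[Si](C)(C)C(C)(C)C)=C/[C@H]2OC(=O)[C@@H](C)[C@H]12 | intermediate
20 | 2-(hydroxymethyl)prop-2-enoic acid | C=C(CO)C(=O)O | starting material
21 | 2-(acetoxymethyl)prop-2-enoic acid | C=C(COC(C)=O)C(=O)O | intermediate
22 | (6R,7R,8S,11S)-8-{[2-(acetoxymethyl)prop-2-enoyl]oxy}-15-{[tert-butyl(dimethyl)silyl]oxy}germacra-1(10)E,4Z-dien-6,12-olide | C=C(COC(C)=O)C(=O)O[C@H]1C/C(C)=C/CC/C(CO[Si](C)(C)C(C)(C)C)=C/[C@H]2OC(=O)[C@@H](C)[C@H]12 | intermediate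
23 | (6R,7R,8S,11S)-8-{[2-(acetoxymethyl)prop-2-enoyl]oxy}-15-hydroxygermacra-1(10)E,4Z-dien-6,12-olide | C=C(COC(C)=O)C(=O)O[C@H]1C/C(C)=C/CC/C(CO)=C/[C@H]2OC(=O)[C@@H](C)[C@H]12 | target

Total step count: 15. Longest linear sequence: 14 steps (steps 1–12, 14 and 15; step 13 is a one-step side branch).

Steps most likely to fail

1. Step 10 (ring closure). Intermolecular allylation may outrun cyclisation and give oligomers, the π-allyl complex may lose a proton to give a 1,3-diene, or the allylic C6–O bond of the lactone may ionise. Fallback, from 13 back to 16: (phenylsulfonyl)nitromethane (Et3N, CH2Cl2) would be added to the butenolide in place of nitromethane to give the nitro(phenylsulfonyl)methyl lactone F1. This doubly stabilised, softer and far less basic carbanion is of the type proven in palladium-mediated medium-ring closures. It would be cyclised with Pd2(dba)3·CHCl3/dppe under slow addition to the 8-nitro-8-(phenylsulfonyl) macrocycle F2. Radical-chain reductive desulfonylation (1-benzyl-1,4-dihydronicotinamide, hν, DMF) would then return the route at 16.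

2. Step 14 (Mitsunobu inversion). The axial alkoxyphosphonium ion may undergo anti elimination towards C7 or C9, and phosphine may add to the acrylate or displace its allylic acetate. Fallback, from 19 back to 22: inversion and acylation would be separated. A Mitsunobu reaction with chloroacetic acid (more acidic, no Michael acceptor) should give the 8α-chloroacetate F4. Thiourea and NaHCO3 in EtOH would release the 8α-alcohol F5 under near-neutral conditions. F5 would then be acylated with retention by 2-(acetoxymethyl)prop-2-enoyl chloride F6 (made from 21 with (COCl)2 and catalytic DMF) and 2,6-lutidine in CH2Cl2 to give 22.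

3. Step 11 (Nef reaction). Deprotonation next to the new ketone may expel the lactone oxygen by β-elimination or epimerise C7, and the acidic titanium medium may trigger transannular cyclisation of the diene or loss of the silyl ether. Fallback, from 16 back to 18: the nitro group would first be reduced to the oxime F3 with SnCl2, PhSH and Et3N in MeCN at rt. The oxime would then be exchanged with aqueous glyoxylic acid in THF, which releases ketone 18 without strong base or low-valent titanium.

Further compounds
F1 | step 10 | (2E,6Z)-6-({[tert-butyl(dimethyl)silyl]oxy}methyl)-2-methyl-7-{(2R,3S,4S)-4-methyl-3-[nitro(phenylsulfonyl)methyl]-5-oxooxolan-2-yl}hepta-2,6-dien-1-yl methyl carbonate (both epimers at the nitro-bearing carbon; C3 label changed by CIP priority only) | O=C1O[C@H](/C=C(CO[Si](C)(C)C(C)(C)C)/CC/C=C(\C)COC(=O)OC)[C@@H](C([N+](=O)[O-])S(=O)(=O)c2ccccc2)[C@@H]1C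
F2 | step 10 | (6R,7S,11S)-15-{[tert-butyl(dimethyl)silyl]oxy}-8-nitro-8-(phenylsulfonyl)germacra-1(10)E,4Z-dien-6,12-olide (both C8 epimers) | [O-][N+](=O)C1(S(=O)(=O)c3ccccc3)C/C(C)=C/CC/C(CO[Si](C)(C)C(C)(C)C)=C/[C@H]2OC(=O)[C@@H](C)[C@H]12
F3 | step 11 | (6R,7R,11S)-15-{[tert-butyl(dimethyl)silyl]oxy}-8-(hydroxyimino)germacra-1(10)E,4Z-dien-6,12-olide (oxime E/Z mixture) | ON=C1C/C(C)=C/CC/C(CO[Si](C)(C)C(C)(C)C)=C/[C@H]2OC(=O)[C@@H](C)[C@H]12
F4 | step 14 | (6R,7R,8S,11S)-8-(chloroacetoxy)-15-{[tert-butyl(dimethyl)silyl]oxy}germacra-1(10)E,4Z-dien-6,12-olide | ClCC(=O)O[C@H]1C/C(C)=C/CC/C(CO[Si](C)(C)C(C)(C)C)=C/[C@H]2OC(=O)[C@@H](C)[C@H]12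
F5 | step 14 | (6R,7R,8S,11S)-15-{[tert-butyl(dimethyl)silyl]oxy}-8-hydroxygermacra-1(10)E,4Z-dien-6,12-olide | O[C@H]1C/C(C)=C/CC/C(CO[Si](C)(C)C(C)(C)C)=C/[C@H]2OC(=O)[C@@H](C)[C@H]12
F6 | step 14 | 2-(acetoxymethyl)prop-2-enoyl chloride | C=C(COC(C)=O)C(Cl)=O
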